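In a one-step world fed steadily by a solid, Q climbs a straight line, and a mean rate read at one time serves for another. Try that on this flask, whose charge lies between those of two earlier runs.

| flask | D | remark | time |
|---|---|---|---|
| beta | 0.050 M | run made earlier |  |
| zeta | 0.20 M | run made earlier |  |
| flask | 0.10 M |  | 12 min |

- beta (time / min: Q / %): 1.00: 4.6; 2.00: 10.6; 2.50: 12.6; 4.00: 20.5; 6.00: 29.1; 10.0: 40.1; 15.0: 32.5
- zeta (time / min: Q / %): 1.00: 1.1; 2.00: 2.3; 2.50: 3.6; 4.00: 5.5; 6.00: 6.9; 10.0: 11.1; 15.0: 12.5

(readings scatter by 0.3 percentage points)

- how much Q there is at 12 min, in percent of the D charged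
- the change that raises the amount of Q at 12 min, in percent of the D charged most ("none" if none brings more than 2 percentage points) (larch / elm / none)
- amount of Q at 12 min, in percent of the D charged, after elm

- larch: doubling the solubility of D, all else as stated
- elm: doubling the dissolution coefficient of D, all else as stated

- solid, in amounts per volume of the solution: D
- at the start none of D is in solution

Put the percentages into molarity and the charge hardly shows (near zero order in the solid): at 6.00 min beta holds 0.0146 M and zeta 0.0138 M. So I reckon two ways. First, the straight line from beta: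

rate = 0.00243 M min⁻¹, so over 12 min Q = 29.1 % of the charge

Second, zeta read between its last two readings:

Q at 12 min = 0.0233 M, or 23.3 % of the charge

They part by 5.8 percentage points, and the straight line cheats. Zeta's mean falls from 0.00230 M min⁻¹ at 6.00 min to 0.00167 M min⁻¹ at 15.0 min, so an early mean overstates a later time on this curve. Carry instead the mean molar rate m, Q in molarity at the asked time divided by that time: 0.00194 M min⁻¹. Beta's mean up to 10.0 min, from a different flask, reads 0.00201 M min⁻¹.

Zeta is a fair guide while the flask keeps solid. Beta's Q reads lower at 15.0 min than at 10.0 min, which I read as its 0.050 M used up near 10.0 min, about 0.00500 M min⁻¹. At that estimated pace the flask uses about 0.0600 M by 12 min, less than its 0.10 M, so I expect solid still there. I commit to 23.3 %.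

The forecast gives 23.5 %, names larch, and puts elm at 27 %, holding that “Doubling the dissolution coefficient helps only as far as dissolution limits supply”.

The flask gives 22.2 %, with 42.7 % of the charge still solid D at 12.0 min. Elm adds 11 points and larch 9.2 points, so the better change is elm, reaching 33.6 %. The flask's own mean rate is 0.00185 M min⁻¹, against the carried 0.00194 M min⁻¹.

    Z ⇌ Q (K = 1.70, k = 0.0299 s⁻¹)
    Q ⇌ G (K = 0.840, k = 6.06 × 10⁻⁴ s⁻¹)
    G ⇌ Z (k = 7.63 × 10⁻⁴ s⁻¹)
    D ⇌ Z, rate k4*(cs4 - [Z]) while solid is left; crystals form when [Z] > cs4 (solubility = 0.0670 M, k = 0.00137 s⁻¹)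
    2 Z → X (k = 0.0924 M⁻¹ s⁻¹)

Take the same flask with 0.25 M of D: 0.00194 M min⁻¹ over 12 min gives 9.31 % of that charge, and the computed result is 8.88 %.

The numbers in the tables stem from a simulated flask on assumed constants; the scatter is artificial.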